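# Proposed total synthesis of CNP0359197.1 by a carbene-catalysed Stetter macrocyclisation

## Analysis of the target

The target is a germacranolide. With germacrane locants (ring C1–C10, C11–C13 on C7, C14 on C10, C15 on C4) it is a ten-membered carbocycle fused across C6–C7 to a butenolide (O6–C12(=O)–C11=C7) and across C4–C5 to an oxirane. Six stereocentres must be delivered: C2 (S, free hydroxyl), C4 (S) and C5 (R) of a trisubstituted epoxide whose two ring bonds are cis, C6 (R, lactone oxygen anti to the epoxide oxygen), C8 (R, methacrylate) and C10 (S, methyl). C4, C5 and C6 are contiguous. C2 and C10 flank the C1 ketone and are both epimerisable. C8 lies between the ring and the butenolide with no neighbouring stereocentre to lean on. The sensitive groups are an acid-labile epoxide, three ester-type groups (acetate, methacrylate, lactone), a polymerisable methacrylate and an α-hydroxy ketone. In addition, C6–H of the butenolide is vinylogously acidic, so base can open the adjacent epoxide or expel the C13 acetate. The difficulty is to close a medium ring that already carries this functionality, with oxygen on five ring carbons, without losing any of it. The plan rests on the 1,4-relationship of the C1 ketone and the C8 oxygen through C10 and C9, with the methyl branch on C10. At the C8-ketone level this is the adduct of a C1 acyl anion and a crotonyl ketone attached to C7, and because C7 and C11 are fully substituted, C10 is the only open acceptor carbon.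

## Retrosynthetic reasoning

The last bonds to go are peripheral. The acyl–O8 bond of the methacrylate and the O2–Si bond are cut, which leads from 31 through 30 to 29, and the C8 carbinol is traced back to the ketone in 28. The oxidation level is raised because only a C8 carbonyl makes C9=C10 an acceptor. Forward, the reduction must pick the conjugated C8 ketone over the C1 ketone and give the 8R alcohol; acylation and desilylation then finish the synthesis.

In 28 the ring is opened at C1–C10, which gives aldehyde 27. This bond is chosen because it joins the two halves of a 1,4-dicarbonyl unit. Cutting it leaves an aldehyde carbon and an enone β-carbon, and every other stereocentre and the complete butenolide stay in one chain. The gain is that the ring and the C10 stereocentre arise in one step. Forward, an acyl-anion equivalent generated at C1 must add to C10 inside the molecule and choose one face of the enone.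

Aldehyde 27 is an α-silyloxy aldehyde and should not be stored. It is taken back by one oxidation to alcohol 26 and by cleavage of a 4-methoxybenzyl ether to 25, so the aldehyde appears only just before the ring closure.

The butenolide of 25 is cut at C7=C11 and at the C12–O6 ester bond. This goes back through mesylate 24, acetate 23, hydroxy lactone 22 and aldol adduct 20 to ketone 14 and keto ester 18. C7 is the α-carbon of the C8 ketone and C11 is the ketone carbon of an α-keto ester, so both bonds follow natural polarity. The geometry of the tetrasubstituted alkene needs no control because the lactone ring enforces it. This avoids a stereodefined tetrasubstituted alkenyl halide, which syn-carbometalation would deliver with the wrong geometry. Keto ester 18 comes from acrylate 15 through 16 by oxidative cleavage of the methylene group.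

Ketone 14 (through 13) is cut at C6–C7 into epoxy aldehyde 10 and pentenone 11. Pentenone 11 supplies C7–C10 and C14 at the final oxidation level, so C8 needs neither protection nor later oxidation. Forward, the aldol addition must set C6 anti to the epoxide oxygen, which is the Felkin–Anh sense for an epoxy aldehyde.

Aldehyde 10 goes back to epoxy alcohol 9 and to the Z-allylic alcohol 8. The C4–C5 epoxide is placed by Sharpless asymmetric epoxidation, which sets both centres by reagent control, and the Z geometry of 8 becomes the cis arrangement of C3 and C6 on the oxirane.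

Alcohol 8 is taken back through ester 7 to ynoate 6 and its alcohol 5. The C15 methyl and the alkene geometry come from one syn-carbometalation of the triple bond, which is the most reliable way to a Z-trisubstituted alkene of this type.

Ynoate 5 is cut at C3–C4 into epoxide 2 and propiolate 3, and 2 is the ether of glycidol 1. C2 therefore comes from the chiral pool, and the future C1 aldehyde is carried as a 4-methoxybenzyl ether from the first step.

## Alternatives that were turned down

Alternative 1: The ring and the lactone would be made together by cutting C6–C7 and the C12–O6 bond. In the forward step, seco compound A2 has a C7 alkenyl iodide cis to a C12 methyl ester at one end and the C6 epoxy aldehyde at the other. Under Nozaki–Hiyama–Kishi conditions (divalent chromium, catalytic nickel) the alkenylchromium adds to the aldehyde, the chromium alkoxide closes the lactone, and the protected core A1 results. In its favour, this closure has firm precedent for medium and large rings. It is not basic, which suits C6–H and the epoxide better than carbene conditions, and it reacts only with the aldehyde. C2, C8 and C10 are already in place, so no late reduction is needed. On precedent and mildness it is stronger than the chosen route. Against it, A2 needs a tetrasubstituted β-iodo enoate of defined geometry bearing the CH2O group, and syn-carbometalation of an ynoate gives the opposite geometry. The seco chain must also carry the C1 ketone with both epimerisable neighbours and the C8 carbinol, each set by its own asymmetric step, through a long linear sequence. The ring closure joins a tetrasubstituted alkenylmetal to an α-branched aldehyde and fixes C6 in a macrocyclic transition state. The chosen route instead builds the butenolide early by aldol chemistry on an open chain. It creates C10 in the ring closure and sets C8 by a catalyst-controlled reduction, so fewer stereocentres must be installed beforehand.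

Alternative 2: The ten-membered ring would come from ring expansion, with C8–C9 formed and C1–C6 broken. In the forward step the potassium alkoxide of the trans-dialkenyl cyclohexenol A4 undergoes an anionic oxy-Cope [3,3] shift through a chair transition state and gives dienone A3. In its favour, this is a classical entry to germacrane rings. The strain of the medium ring is paid for by enolate formation, no dilution is needed, and the chair relays both alkene geometries and C8 from A4. For the ring-forming event itself it is more reliable than the chosen route. Against it, A3 is far from the target. It has no butenolide and no C11–C13, and C6 is a ketone. C4=C5 must still be epoxidised from one face of a flexible ring. C1=C10 must be converted into the C1 ketone and the C10 methyl stereocentre, and the lactone must be annulated at C7. Each of these steps depends on medium-ring conformational control. The chosen route closes the ring with every carbon and every oxygen except the C8 oxidation level already in place, and needs three steps after the closure.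

Alternative 3: The ring would be closed at C3–C4. In the forward step, A6 carries a Z-alkenyl iodide at C4 and a 1-substituted cyclopropanol at C1. A palladium catalyst with a bulky biarylphosphine inserts into the C–I bond, the cyclopropanol opens to a palladium homoenolate, and reductive elimination forms C3–C4 and unveils the C1 ketone in A5. In its favour, the butenolide, C6, C8 and C10 are set before the closure. C10 is not created in the ring-closing step, which is a real advantage over the chosen route. Cyclopropanol ring-opening cross-coupling is known chemistry. Against it, A5 has neither the C2 oxygen nor the epoxide. A late α-hydroxylation would have to choose C2 over the more substituted C10 and set its configuration. The 4Z alkene would have to be epoxidised from one face next to the butenolide. β-Hydride elimination from the homoenolate to an enone competes with a slow ten-membered reductive elimination, and base is still needed. Both closures lack precedent at this ring size, so the novelty risk is comparable. The chosen route places C2 from the chiral pool and the epoxide by Sharpless epoxidation before the closure, and leaves only routine steps after it.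

Key step: step 18

Remark: locants C1–C15 are the germacrane locants of the target and are used for every intermediate; TBS = tert-butyldimethylsilyl, TES = triethylsilyl, PMB = 4-methoxybenzyl; 20–24 are carried as mixtures at C7 and C11 because both carbons become sp2 in step 15.

## Route

Step 1
Reactants: 1 (R)-glycidol
Product: 2 (S)-glycidyl 4-methoxybenzyl ether [(2S)-2-[(4-methoxybenzyloxy)methyl]oxirane]
Conditions: NaH, 4-methoxybenzyl chloride, n-Bu4NI (cat.), THF/DMF, 0 °C to rt
Reagents that add atoms: 4-methoxybenzyl chloride, COc1ccc(CCl)cc1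
Why: Williamson etherification of the sodium alkoxide of 1; no bond to the stereocentre is made or broken (a Payne shift of glycidol regenerates the same enantiomer), and the descriptor changes from R to S only because the ether carbon now outranks the ring CH2.

Step 2
Reactants: 2 (S)-glycidyl 4-methoxybenzyl ether; 3 ethyl propiolate
Product: 5 ethyl (5S)-5-hydroxy-6-(4-methoxybenzyloxy)hex-2-ynoate, via lithium ethyl propiolate 4 (not isolated)
Conditions: 3, n-BuLi, THF, −78 °C; BF3·OEt2; then 2, −78 °C
Reagents that add atoms: none
Why: Yamaguchi–Hirao alkynylation: the BF3-activated epoxide is opened at its unsubstituted carbon by acetylide 4 (SN2), which forms C3–C4 and leaves the carbinol centre, the future C2 (S), untouched.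

Step 3
Reactants: 5 ethyl (5S)-5-hydroxy-6-(4-methoxybenzyloxy)hex-2-ynoate
Product: 6 ethyl (5S)-5-(tert-butyldimethylsilyloxy)-6-(4-methoxybenzyloxy)hex-2-ynoate
Conditions: TBSCl, imidazole, DMF, rt
Reagents that add atoms: tert-butyldimethylsilyl chloride, CC(C)(C)[Si](C)(C)Cl
Why: Standard silylation of a secondary alcohol; the silyl ether blocks δ-lactonisation in the next two steps and stays on O2 until the last step.

Step 4
Reactants: 6 ethyl (5S)-5-(tert-butyldimethylsilyloxy)-6-(4-methoxybenzyloxy)hex-2-ynoate
Product: 7 ethyl (2Z,5S)-5-(tert-butyldimethylsilyloxy)-6-(4-methoxybenzyloxy)-3-methylhex-2-enoate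
Conditions: MeLi, CuI, THF, 0 °C; then 6, −78 °C; MeOH, −78 °C
Reagents that add atoms: lithium dimethylcuprate, [Li+].C[Cu-]C (made in the flask from methyllithium, [Li]C, and CuI)
Why: Syn-carbocupration of the ynoate with protonation in the cold places the new methyl (C15) cis to hydrogen, so the chain and the ester are cis (Z); this is the nerol-type geometry that later gives the cis-substituted epoxide.

Step 5
Reactants: 7 ethyl (2Z,5S)-5-(tert-butyldimethylsilyloxy)-6-(4-methoxybenzyloxy)-3-methylhex-2-enoate
Product: 8 (2Z,5S)-5-(tert-butyldimethylsilyloxy)-6-(4-methoxybenzyloxy)-3-methylhex-2-en-1-ol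
Conditions: i-Bu2AlH, CH2Cl2, −78 °C; aqueous potassium sodium tartrate (KNaC4H4O6)
Reagents that add atoms: none
Why: 1,2-Reduction of the conjugated ester to the allylic alcohol by the aluminium hydride; the trisubstituted Z-alkene is configurationally stable under these conditions.

Step 6
Reactants: 8 (2Z,5S)-5-(tert-butyldimethylsilyloxy)-6-(4-methoxybenzyloxy)-3-methylhex-2-en-1-ol
Product: 9 [(2R,3S)-3-[(2S)-2-(tert-butyldimethylsilyloxy)-3-(4-methoxybenzyloxy)propyl]-3-methyloxiran-2-yl]methanol
Conditions: Ti(OiPr)4 (10 mol%), diethyl D-(−)-tartrate (12 mol%), t-BuOOH, 4 Å molecular sieves, CH2Cl2, −20 °C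
Reagents that add atoms: tert-butyl hydroperoxide, CC(C)(C)OO
Why: Sharpless asymmetric epoxidation of a Z-3,3-disubstituted allylic alcohol: the D-(−)-tartrate complex delivers oxygen to the face that gives the (2R,3S)-epoxy alcohol (the sense known for nerol), which sets C5 (R) and C4 (S) under reagent control and keeps C3 and C6 cis on the oxirane.

Step 7
Reactants: 9 [(2R,3S)-3-[(2S)-2-(tert-butyldimethylsilyloxy)-3-(4-methoxybenzyloxy)propyl]-3-methyloxiran-2-yl]methanol
Product: 10 (2S,3S)-3-[(2S)-2-(tert-butyldimethylsilyloxy)-3-(4-methoxybenzyloxy)propyl]-3-methyloxirane-2-carbaldehyde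
Conditions: Dess–Martin periodinane, pyridine, CH2Cl2, 0 °C to rt
Reagents that add atoms: none
Why: Dess–Martin oxidation of the primary epoxy alcohol under buffered conditions; the α-carbon is an oxirane carbon and does not enolise, so C5 is safe (its descriptor becomes S only through the higher priority of CHO).

Step 8
Reactants: 10 (2S,3S)-3-[(2S)-2-(tert-butyldimethylsilyloxy)-3-(4-methoxybenzyloxy)propyl]-3-methyloxirane-2-carbaldehyde; 11 (E)-pent-3-en-2-one
Product: 13 (2E,6R)-6-hydroxy-6-[(2R,3S)-3-[(2S)-2-(tert-butyldimethylsilyloxy)-3-(4-methoxybenzyloxy)propyl]-3-methyloxiran-2-yl]hex-2-en-4-one, via lithium dienolate 12 (not isolated)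
Conditions: 11, LiN(i-Pr)2, THF, −78 °C; then 10, −78 °C; AcOH, −78 °C
Reagents that add atoms: none
Why: Aldol addition of the kinetic lithium dienolate 12 to the aldehyde; in the Felkin–Anh (and Cornforth) arrangement the epoxide C–O bond is anti to the incoming enolate, which passes the hydrogen on C5, so C6 is formed R with its oxygen anti to the epoxide oxygen, the sense that cis-substituted epoxy aldehydes follow most reliably.

Step 9
Reactants: 13 (2E,6R)-6-hydroxy-6-[(2R,3S)-3-[(2S)-2-(tert-butyldimethylsilyloxy)-3-(4-methoxybenzyloxy)propyl]-3-methyloxiran-2-yl]hex-2-en-4-one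
Product: 14 (2E,6R)-6-(triethylsilyloxy)-6-[(2R,3S)-3-[(2S)-2-(tert-butyldimethylsilyloxy)-3-(4-methoxybenzyloxy)propyl]-3-methyloxiran-2-yl]hex-2-en-4-one
Conditions: TESCl, imidazole, CH2Cl2, 0 °C
Reagents that add atoms: triethylsilyl chloride, CC[Si](Cl)(CC)CC
Why: Silylation of the β-hydroxy ketone, so that the second enolisation at C7 meets a poor leaving group at C6 and no free alkoxide sits next to the epoxide.

Step 10
Reactants: 15 methyl 2-(hydroxymethyl)prop-2-enoate
Product: 16 methyl 2-[(triethylsilyloxy)methyl]prop-2-enoate
Conditions: TESCl, imidazole, CH2Cl2, 0 °C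
Reagents that add atoms: triethylsilyl chloride, CC[Si](Cl)(CC)CC
Why: Routine silylation of the primary allylic alcohol; the same silyl group as on O6 is chosen so that both fall together in step 13.

Step 11
Reactants: 16 methyl 2-[(triethylsilyloxy)methyl]prop-2-enoate
Product: 18 methyl 2-oxo-3-(triethylsilyloxy)propanoate, via ozonide 17 (not isolated)
Conditions: O3, CH2Cl2, −78 °C; then PPh3, −78 °C to rt
Reagents that add atoms: ozone, [O-][O+]=O
Why: Ozonolysis of the 1,1-disubstituted alkene through ozonide 17; reductive cleavage with the phosphine gives the α-keto ester, which is dried and used fresh.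

Step 12
Reactants: 14 (2E,6R)-6-(triethylsilyloxy)-6-[(2R,3S)-3-[(2S)-2-(tert-butyldimethylsilyloxy)-3-(4-methoxybenzyloxy)propyl]-3-methyloxiran-2-yl]hex-2-en-4-one; 18 methyl 2-oxo-3-(triethylsilyloxy)propanoate
Product: 20 methyl (4R)-3-[(E)-but-2-enoyl]-2-hydroxy-4-[(2R,3S)-3-[(2S)-2-(tert-butyldimethylsilyloxy)-3-(4-methoxybenzyloxy)propyl]-3-methyloxiran-2-yl]-4-(triethylsilyloxy)-2-[(triethylsilyloxy)methyl]butanoate (epimers at C7 and C11), via lithium enolate 19 (not isolated)
Conditions: 14, LiN(i-Pr)2, THF, −78 °C; then 18, −78 °C; AcOH, −78 °C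
Reagents that add atoms: none
Why: Kinetic deprotonation of 14 can only occur at C7 (the other α-carbon is vinylic), and the lithium enolate adds to the very electrophilic ketone carbonyl of 18 (aldol addition), which forms C7–C11; the two new centres are not controlled and are both removed in step 15.

Step 13
Reactants: 20 methyl (4R)-3-[(E)-but-2-enoyl]-2-hydroxy-4-[(2R,3S)-3-[(2S)-2-(tert-butyldimethylsilyloxy)-3-(4-methoxybenzyloxy)propyl]-3-methyloxiran-2-yl]-4-(triethylsilyloxy)-2-[(triethylsilyloxy)methyl]butanoate
Product: 22 (5R)-4-[(E)-but-2-enoyl]-3-hydroxy-3-(hydroxymethyl)-5-[(2R,3S)-3-[(2S)-2-(tert-butyldimethylsilyloxy)-3-(4-methoxybenzyloxy)propyl]-3-methyloxiran-2-yl]oxolan-2-one (epimers at C7 and C11), via triol ester 21 (not isolated)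
Conditions: HF·pyridine, pyridine, THF, 0 °C to rt
Reagents that add atoms: none
Why: Buffered HF·pyridine removes the two triethylsilyl ethers while the secondary TBS ether survives; the freed O6–H then closes the γ-lactone on the C12 methyl ester (5-exo-trig acyl substitution, helped by the quaternary C11).

Step 14
Reactants: 22 (5R)-4-[(E)-but-2-enoyl]-3-hydroxy-3-(hydroxymethyl)-5-[(2R,3S)-3-[(2S)-2-(tert-butyldimethylsilyloxy)-3-(4-methoxybenzyloxy)propyl]-3-methyloxiran-2-yl]oxolan-2-one
Product: 23 [(5R)-4-[(E)-but-2-enoyl]-3-hydroxy-2-oxo-5-[(2R,3S)-3-[(2S)-2-(tert-butyldimethylsilyloxy)-3-(4-methoxybenzyloxy)propyl]-3-methyloxiran-2-yl]oxolan-3-yl]methyl acetate (epimers at C7 and C11)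
Conditions: Ac2O, pyridine, CH2Cl2, 0 °C
Reagents that add atoms: acetic anhydride, CC(=O)OC(C)=O
Why: Acetylation without an acyl-transfer catalyst takes the primary C13 hydroxyl and leaves the hindered tertiary C11 hydroxyl free; this installs the acetate of the target.

Step 15
Reactants: 23 [(5R)-4-[(E)-but-2-enoyl]-3-hydroxy-2-oxo-5-[(2R,3S)-3-[(2S)-2-(tert-butyldimethylsilyloxy)-3-(4-methoxybenzyloxy)propyl]-3-methyloxiran-2-yl]oxolan-3-yl]methyl acetate
Product: 25 [(5R)-4-[(E)-but-2-enoyl]-5-[(2R,3S)-3-[(2S)-2-(tert-butyldimethylsilyloxy)-3-(4-methoxybenzyloxy)propyl]-3-methyloxiran-2-yl]-2-oxo-2,5-dihydrofuran-3-yl]methyl acetate, via tertiary mesylate 24 (not isolated)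
Conditions: MsCl, Et3N, CH2Cl2, −20 to 0 °C
Reagents that add atoms: none
Why: Sulfene-type mesylation of the tertiary alcohol followed by E1cB elimination: C7–H is α to the C8 ketone and the exocyclic mesylate can align with the enolate, whereas expulsion of the ring oxygen at C6 would be the reverse of a 5-endo-trig addition; all diastereomers converge on the tetrasubstituted butenolide, whose geometry is fixed by the ring.

Step 16
Reactants: 25 [(5R)-4-[(E)-but-2-enoyl]-5-[(2R,3S)-3-[(2S)-2-(tert-butyldimethylsilyloxy)-3-(4-methoxybenzyloxy)propyl]-3-methyloxiran-2-yl]-2-oxo-2,5-dihydrofuran-3-yl]methyl acetate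
Product: 26 [(5R)-4-[(E)-but-2-enoyl]-5-[(2R,3S)-3-[(2S)-2-(tert-butyldimethylsilyloxy)-3-hydroxypropyl]-3-methyloxiran-2-yl]-2-oxo-2,5-dihydrofuran-3-yl]methyl acetate
Conditions: DDQ, CH2Cl2/pH 7 buffer, 0 °C
Reagents that add atoms: none
Why: Oxidative cleavage of the 4-methoxybenzyl ether through the benzylic oxocarbenium ion; the electron-poor alkenes, the epoxide, the acetate and the silyl ether are inert under buffered conditions.

Step 17
Reactants: 26 [(5R)-4-[(E)-but-2-enoyl]-5-[(2R,3S)-3-[(2S)-2-(tert-butyldimethylsilyloxy)-3-hydroxypropyl]-3-methyloxiran-2-yl]-2-oxo-2,5-dihydrofuran-3-yl]methyl acetate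
Product: 27 [(5R)-4-[(E)-but-2-enoyl]-5-[(2R,3S)-3-[(2S)-2-(tert-butyldimethylsilyloxy)-3-oxopropyl]-3-methyloxiran-2-yl]-2-oxo-2,5-dihydrofuran-3-yl]methyl acetate (seco aldehyde)
Conditions: Dess–Martin periodinane, pyridine, CH2Cl2, 0 °C
Reagents that add atoms: none
Why: Dess–Martin oxidation to the α-silyloxy aldehyde under buffered, non-enolising conditions; 27 is used at once so that C2 keeps its configuration.

Step 18
Reactants: 27 [(5R)-4-[(E)-but-2-enoyl]-5-[(2R,3S)-3-[(2S)-2-(tert-butyldimethylsilyloxy)-3-oxopropyl]-3-methyloxiran-2-yl]-2-oxo-2,5-dihydrofuran-3-yl]methyl acetate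
Product: 28 (2S,4S,5R,6R,10S)-13-acetoxy-2-(tert-butyldimethylsilyloxy)-4,5-epoxy-1,8-dioxogermacr-7(11)-en-12,6-olide
Conditions: (5aS,10bR)-2-(pentafluorophenyl)-5a,10b-dihydro-4H,6H-indeno[2,1-b][1,2,4]triazolo[4,3-d][1,4]oxazin-2-ium tetrafluoroborate (30 mol%), KN(SiMe3)2 (27 mol%), toluene, 23 °C; slow addition of 27 to a final 0.002 M
Reagents that add atoms: none
Why: Proposed new method: the free triazolylidene adds to the C1 aldehyde of 27, proton transfer gives the enaminol (Breslow-type) acyl-anion equivalent, this attacks C10 of the crotonyl ketone, and proton transfer to C9 with loss of the carbene gives the C1,C8-diketone 28. The closest known reaction type is the intramolecular Stetter reaction of aliphatic aldehydes with tethered enones and enoates under aminoindanol-derived triazolium catalysis, which is established for five- and six-membered rings but not for a ten-membered ring or for an acceptor whose C=C and C=O both end up in the ring. The one ring formed, the C1–C10 carbocycle, closes by a 10-endo-trig conjugate addition; a ten-membered transition state leaves room for the required approach to C10, and the cis-epoxide and the planar butenolide remove several rotors and turn the chain back on itself. C10 is the one new stereocentre, and its S configuration is to be set by the enone face that the chiral carbene adduct can reach; because C10–H is α to the new C1 ketone, an unfavourable ratio could in principle be corrected by equilibration. Site selectivity needs no control, since the other electrophilic carbons, C7 and C11, are fully substituted and would give seven- or eight-membered rings. Selectivity against acyloin dimerisation and intermolecular Stetter addition rests on slow addition at high dilution. The base is kept below the triazolium loading so that no free amide base is present, because loss of the vinylogously acidic C6–H would open the epoxide or expel the C13 acetate. The silyloxy group on C2 is a poor leaving group, which argues against redox elimination from the enaminol, and C2 itself is not enolised at any point of the cycle.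

Step 19
Reactants: 28 (2S,4S,5R,6R,10S)-13-acetoxy-2-(tert-butyldimethylsilyloxy)-4,5-epoxy-1,8-dioxogermacr-7(11)-en-12,6-olide
Product: 29 (2S,4S,5R,6R,8R,10S)-13-acetoxy-2-(tert-butyldimethylsilyloxy)-4,5-epoxy-8-hydroxy-1-oxogermacr-7(11)-en-12,6-olide
Conditions: (S)-1-methyl-3,3-diphenyltetrahydro-1H,3H-pyrrolo[1,2-c][1,3,2]oxazaborole (0.5 equiv), catecholborane, toluene, −78 °C
Reagents that add atoms: none
Why: Corey–Bakshi–Shibata reduction: the oxazaborolidine binds the conjugated, less hindered C8 ketone with C7 as the large sp2 substituent and C9H2 as the small one, so the (S)-catalyst should deliver hydride to give the 8R carbinol, while the C1 ketone, flanked by two branched carbons, reacts far more slowly; at −78 °C catecholborane gives 1,2-reduction.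

Step 20
Reactants: 29 (2S,4S,5R,6R,8R,10S)-13-acetoxy-2-(tert-butyldimethylsilyloxy)-4,5-epoxy-8-hydroxy-1-oxogermacr-7(11)-en-12,6-olide
Product: 30 (2S,4S,5R,6R,8R,10S)-13-acetoxy-2-(tert-butyldimethylsilyloxy)-4,5-epoxy-8-(2-methylprop-2-enoyloxy)-1-oxogermacr-7(11)-en-12,6-olide
Conditions: methacrylic anhydride, Et3N, 4-(dimethylamino)pyridine (cat.), CH2Cl2, 0 °C
Reagents that add atoms: methacrylic anhydride, C=C(C)C(=O)OC(=O)C(C)=C
Why: Acyl-transfer catalysed esterification of the secondary allylic alcohol with the anhydride; a short exposure to amine at 0 °C spares C6–H and the α-silyloxy ketone, and acylation of the open hydroxy ketone drains any transannular hemiketal.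

Step 21
Reactants: 30 (2S,4S,5R,6R,8R,10S)-13-acetoxy-2-(tert-butyldimethylsilyloxy)-4,5-epoxy-8-(2-methylprop-2-enoyloxy)-1-oxogermacr-7(11)-en-12,6-olide
Product: 31 (2S,4S,5R,6R,8R,10S)-13-acetoxy-4,5-epoxy-2-hydroxy-8-(2-methylprop-2-enoyloxy)-1-oxogermacr-7(11)-en-12,6-olide (CNP0359197.1)
Conditions: HF·pyridine, pyridine, THF, 0 °C to rt
Reagents that add atoms: none
Why: Fluoride-mediated cleavage of the secondary silyl ether with pyridine-buffered HF·pyridine, conditions expected to leave the epoxide, the three ester-type groups and the centres at C2 and C10 untouched.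

## Compound list

1 | (R)-glycidol | OC[C@@H]1CO1 | starting material
2 | (S)-glycidyl 4-methoxybenzyl ether | COc1ccc(COC[C@@H]2CO2)cc1 | intermediate
3 | ethyl propiolate | C#CC(=O)OCC | starting material
4 | lithium ethyl propiolate (not isolated) | [Li]C#CC(=O)OCC | intermediate
5 | ethyl (5S)-5-hydroxy-6-(4-methoxybenzyloxy)hex-2-ynoate | CCOC(=O)C#CC[C@H](O)COCc1ccc(OC)cc1 | intermediate
6 | ethyl (5S)-5-(tert-butyldimethylsilyloxy)-6-(4-methoxybenzyloxy)hex-2-ynoate | CCOC(=O)C#CC[C@H](O[Si](C)(C)C(C)(C)C)COCc1ccc(OC)cc1 | intermediate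
7 | ethyl (2Z,5S)-5-(tert-butyldimethylsilyloxy)-6-(4-methoxybenzyloxy)-3-methylhex-2-enoate | CCOC(=O)/C=C(C)\C[C@H](O[Si](C)(C)C(C)(C)C)COCc1ccc(OC)cc1 | intermediate
8 | (2Z,5S)-5-(tert-butyldimethylsilyloxy)-6-(4-methoxybenzyloxy)-3-methylhex-2-en-1-ol | OC/C=C(C)\C[C@H](O[Si](C)(C)C(C)(C)C)COCc1ccc(OC)cc1 | intermediate
9 | [(2R,3S)-3-[(2S)-2-(tert-butyldimethylsilyloxy)-3-(4-methoxybenzyloxy)propyl]-3-methyloxiran-2-yl]methanol | OC[C@H]1O[C@@]1(C)C[C@H](O[Si](C)(C)C(C)(C)C)COCc1ccc(OC)cc1 | intermediate
10 | (2S,3S)-3-[(2S)-2-(tert-butyldimethylsilyloxy)-3-(4-methoxybenzyloxy)propyl]-3-methyloxirane-2-carbaldehyde | O=C[C@H]1O[C@@]1(C)C[C@H](O[Si](C)(C)C(C)(C)C)COCc1ccc(OC)cc1 | intermediate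
11 | (E)-pent-3-en-2-one | C/C=C/C(C)=O | starting material
12 | lithium (E)-penta-1,3-dien-2-olate (not isolated) | C/C=C/C(=C)O[Li] | intermediate
13 | (2E,6R)-6-hydroxy-6-[(2R,3S)-3-[(2S)-2-(tert-butyldimethylsilyloxy)-3-(4-methoxybenzyloxy)propyl]-3-methyloxiran-2-yl]hex-2-en-4-one | C/C=C/C(=O)C[C@@H](O)[C@H]1O[C@@]1(C)C[C@H](O[Si](C)(C)C(C)(C)C)COCc1ccc(OC)cc1 | intermediate
14 | (2E,6R)-6-(triethylsilyloxy)-6-[(2R,3S)-3-[(2S)-2-(tert-butyldimethylsilyloxy)-3-(4-methoxybenzyloxy)propyl]-3-methyloxiran-2-yl]hex-2-en-4-one | C/C=C/C(=O)C[C@@H](O[Si](CC)(CC)CC)[C@H]1O[C@@]1(C)C[C@H](O[Si](C)(C)C(C)(C)C)COCc1ccc(OC)cc1 | intermediate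
15 | methyl 2-(hydroxymethyl)prop-2-enoate | C=C(CO)C(=O)OC | starting material
16 | methyl 2-[(triethylsilyloxy)methyl]prop-2-enoate | C=C(CO[Si](CC)(CC)CC)C(=O)OC | intermediate
17 | methyl 3-[(triethylsilyloxy)methyl]-1,2,4-trioxolane-3-carboxylate (ozonide, not isolated) | COC(=O)C1(CO[Si](CC)(CC)CC)OCOO1 | intermediate
18 | methyl 2-oxo-3-(triethylsilyloxy)propanoate | COC(=O)C(=O)CO[Si](CC)(CC)CC | intermediate
19 | lithium enolate of 14 at C7=C8 (not isolated) | C/C=C/C(O[Li])=C[C@@H](O[Si](CC)(CC)CC)[C@H]1O[C@@]1(C)C[C@H](O[Si](C)(C)C(C)(C)C)COCc1ccc(OC)cc1 | intermediate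
20 | methyl (4R)-3-[(E)-but-2-enoyl]-2-hydroxy-4-[(2R,3S)-3-[(2S)-2-(tert-butyldimethylsilyloxy)-3-(4-methoxybenzyloxy)propyl]-3-methyloxiran-2-yl]-4-(triethylsilyloxy)-2-[(triethylsilyloxy)methyl]butanoate (epimers at C7 and C11) | C/C=C/C(=O)C([C@@H](O[Si](CC)(CC)CC)[C@H]1O[C@@]1(C)C[C@H](O[Si](C)(C)C(C)(C)C)COCc1ccc(OC)cc1)C(O)(CO[Si](CC)(CC)CC)C(=O)OC | intermediate
21 | methyl (4R)-3-[(E)-but-2-enoyl]-2,4-dihydroxy-2-(hydroxymethyl)-4-[(2R,3S)-3-[(2S)-2-(tert-butyldimethylsilyloxy)-3-(4-methoxybenzyloxy)propyl]-3-methyloxiran-2-yl]butanoate (triol ester, not isolated) | C/C=C/C(=O)C([C@@H](O)[C@H]1O[C@@]1(C)C[C@H](O[Si](C)(C)C(C)(C)C)COCc1ccc(OC)cc1)C(O)(CO)C(=O)OC | intermediate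
22 | (5R)-4-[(E)-but-2-enoyl]-3-hydroxy-3-(hydroxymethyl)-5-[(2R,3S)-3-[(2S)-2-(tert-butyldimethylsilyloxy)-3-(4-methoxybenzyloxy)propyl]-3-methyloxiran-2-yl]oxolan-2-one (epimers at C7 and C11) | C/C=C/C(=O)C1[C@H]([C@H]2O[C@@]2(C)C[C@H](O[Si](C)(C)C(C)(C)C)COCc2ccc(OC)cc2)OC(=O)C1(O)CO | intermediate
23 | [(5R)-4-[(E)-but-2-enoyl]-3-hydroxy-2-oxo-5-[(2R,3S)-3-[(2S)-2-(tert-butyldimethylsilyloxy)-3-(4-methoxybenzyloxy)propyl]-3-methyloxiran-2-yl]oxolan-3-yl]methyl acetate (epimers at C7 and C11) | C/C=C/C(=O)C1[C@H]([C@H]2O[C@@]2(C)C[C@H](O[Si](C)(C)C(C)(C)C)COCc2ccc(OC)cc2)OC(=O)C1(O)COC(C)=O | intermediate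
24 | C11 methanesulfonate of 23 (not isolated) | C/C=C/C(=O)C1[C@H]([C@H]2O[C@@]2(C)C[C@H](O[Si](C)(C)C(C)(C)C)COCc2ccc(OC)cc2)OC(=O)C1(OS(C)(=O)=O)COC(C)=O | intermediate
25 | [(5R)-4-[(E)-but-2-enoyl]-5-[(2R,3S)-3-[(2S)-2-(tert-butyldimethylsilyloxy)-3-(4-methoxybenzyloxy)propyl]-3-methyloxiran-2-yl]-2-oxo-2,5-dihydrofuran-3-yl]methyl acetate | C/C=C/C(=O)C1=C(COC(C)=O)C(=O)O[C@H]1[C@H]1O[C@@]1(C)C[C@H](O[Si](C)(C)C(C)(C)C)COCc1ccc(OC)cc1 | intermediate
26 | [(5R)-4-[(E)-but-2-enoyl]-5-[(2R,3S)-3-[(2S)-2-(tert-butyldimethylsilyloxy)-3-hydroxypropyl]-3-methyloxiran-2-yl]-2-oxo-2,5-dihydrofuran-3-yl]methyl acetate | C/C=C/C(=O)C1=C(COC(C)=O)C(=O)O[C@H]1[C@H]1O[C@@]1(C)C[C@H](O[Si](C)(C)C(C)(C)C)CO | intermediate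
27 | [(5R)-4-[(E)-but-2-enoyl]-5-[(2R,3S)-3-[(2S)-2-(tert-butyldimethylsilyloxy)-3-oxopropyl]-3-methyloxiran-2-yl]-2-oxo-2,5-dihydrofuran-3-yl]methyl acetate | C/C=C/C(=O)C1=C(COC(C)=O)C(=O)O[C@H]1[C@H]1O[C@@]1(C)C[C@H](O[Si](C)(C)C(C)(C)C)C=O | intermediate
28 | (2S,4S,5R,6R,10S)-13-acetoxy-2-(tert-butyldimethylsilyloxy)-4,5-epoxy-1,8-dioxogermacr-7(11)-en-12,6-olide | O=C1C[C@H](C)C(=O)[C@@H](O[Si](C)(C)C(C)(C)C)C[C@]2(C)O[C@@H]2[C@@H]2OC(=O)C(COC(C)=O)=C21 | intermediate
29 | (2S,4S,5R,6R,8R,10S)-13-acetoxy-2-(tert-butyldimethylsilyloxy)-4,5-epoxy-8-hydroxy-1-oxogermacr-7(11)-en-12,6-olide | O[C@@H]1C[C@H](C)C(=O)[C@@H](O[Si](C)(C)C(C)(C)C)C[C@]2(C)O[C@@H]2[C@@H]2OC(=O)C(COC(C)=O)=C21 | intermediate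
30 | (2S,4S,5R,6R,8R,10S)-13-acetoxy-2-(tert-butyldimethylsilyloxy)-4,5-epoxy-8-(2-methylprop-2-enoyloxy)-1-oxogermacr-7(11)-en-12,6-olide | C=C(C)C(=O)O[C@@H]1C[C@H](C)C(=O)[C@@H](O[Si](C)(C)C(C)(C)C)C[C@]2(C)O[C@@H]2[C@@H]2OC(=O)C(COC(C)=O)=C21 | intermediate
31 | (2S,4S,5R,6R,8R,10S)-13-acetoxy-4,5-epoxy-2-hydroxy-8-(2-methylprop-2-enoyloxy)-1-oxogermacr-7(11)-en-12,6-olide (CNP0359197.1) | C=C(C)C(=O)O[C@@H]1C[C@H](C)C(=O)[C@@H](O)C[C@]2(C)O[C@@H]2[C@@H]2OC(=O)C(COC(C)=O)=C21 | target

## Step count and least certain steps

Total step count: 21. Longest linear sequence: 19 steps (steps 1–9 and 12–21, from 1 to 31); steps 10 and 11 are the two-step branch to 18.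

Step 18 (key step, new method). The ten-membered closure may be slower than intermolecular acyloin formation and oligomerisation of the aldehyde. The carbene, itself a base, may remove C6–H and so trigger eliminative opening of the epoxide or loss of the C13 acetate. Facial selection at C10 may be poor if the catalyst is mismatched with the substrate, and any attempt to equilibrate C10 risks epimerisation at C2. The antipodal triazolium salt is the first recourse for selectivity. The fallback uses known radical chemistry under neutral conditions. Aldehyde 27 is oxidised (NaClO2, NaH2PO4, 2-methylbut-2-ene) to the C1 carboxylic acid F1, which is converted with diphenyl diselenide and tributylphosphine into the Se-phenyl selenoester F2. Slow addition of n-Bu3SnH and azobisisobutyronitrile to F2 in hot benzene at high dilution generates the C1 acyl radical, which adds to C10 of the enone (acyl radical macrocyclisation). Hydrogen transfer to the C9 radical gives 28, where the route is rejoined; the C10 epimers would have to be separated. Decarbonylation of the α-silyloxy acyl radical is the weak point of this fallback.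

Step 12. Proton transfer from the enolisable keto ester to the enolate may compete with addition. The enolate may open the neighbouring epoxide (cyclopropane formation) or lose silyloxide if it warms, and the tertiary aldolate may revert. Fallback from 14: the same enolate is trapped with chlorotrimethylsilane as the trimethylsilyl enol ether F3. F3 is added to 18 in a Mukaiyama aldol reaction catalysed by Cu(OTf)2 with 2,2'-isopropylidenebis(4-tert-butyl-2-oxazoline); the divalent copper chelates the keto ester and no basic species is present. The product, the C11 trimethylsilyl ether F4, enters step 13 unchanged, where HF·pyridine removes all three silyl groups, and the route is rejoined at 22.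

Step 15. Sulfonylation of the hindered tertiary alcohol may be slow. Elimination may run in the wrong direction, with ring opening of the lactone at C6. The amine may degrade the product through enolisation at C6. The fallback moves the elimination ahead of the lactonisation. From 14 and 18 the aldol reaction of step 12 is repeated and the lithium aldolate is quenched with acetic anhydride, giving the C11 acetate F5. DBU then eliminates acetic acid across C7–C11, acetate being the only good leaving group β to the enolate, to give the ene-keto ester F6 as a mixture of alkene isomers. HF·pyridine frees O6–H and O13–H. The isomer with C6 cis to C12 lactonises to the hydroxymethyl butenolide F7, and the other isomer is returned to the pool by iodine-catalysed photoisomerisation. Acetylation of F7 (Ac2O, pyridine) gives 25.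

Step 19. The C1 ketone may be reduced competitively. Conjugate reduction may occur. The conformation of the ten-membered ring may override the catalyst and lower the facial selectivity at C8. Transannular hemiketal formation between O8 and C1 may complicate isolation. Fallback from 28: Luche reduction (NaBH4, CeCl3·7H2O, MeOH, −78 °C) under substrate control. If this gives mainly the 8S alcohol F8, Mitsunobu esterification of F8 with methacrylic acid (PPh3, diisopropyl azodicarboxylate) inverts C8 and gives 30 directly, so step 20 is skipped.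

Step 8. Discrimination between the two faces of the aldehyde by the lithium enolate may be insufficient. The lithium aldolate may revert or undergo Payne-type epoxide migration if it warms before the quench. The fallback is a chromium Reformatsky reaction under neutral conditions. Enolate 12 is brominated with N-bromosuccinimide to (E)-1-bromopent-3-en-2-one F9. F9 and aldehyde 10 are treated with CrCl2 in THF, and the trivalent chromium enolate adds to the aldehyde with Felkin selectivity and without basic species, giving 13.

## Further compounds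

F1 | step 18 | C1 carboxylic acid corresponding to aldehyde 27 (CHO replaced by CO2H, all stereocentres as in 27) | C/C=C/C(=O)C1=C(COC(C)=O)C(=O)O[C@H]1[C@H]1O[C@@]1(C)C[C@H](O[Si](C)(C)C(C)(C)C)C(=O)O
F2 | step 18 | Se-phenyl selenoester of F1 | C/C=C/C(=O)C1=C(COC(C)=O)C(=O)O[C@H]1[C@H]1O[C@@]1(C)C[C@H](O[Si](C)(C)C(C)(C)C)C(=O)[Se]c1ccccc1
F3 | step 12 | trimethylsilyl enol ether of 14 (C7=C8, O8–SiMe3) | C/C=C/C(O[Si](C)(C)C)=C[C@@H](O[Si](CC)(CC)CC)[C@H]1O[C@@]1(C)C[C@H](O[Si](C)(C)C(C)(C)C)COCc1ccc(OC)cc1
F4 | step 12 | C11 trimethylsilyl ether of aldol adduct 20 (epimers at C7 and C11) | C/C=C/C(=O)C([C@@H](O[Si](CC)(CC)CC)[C@H]1O[C@@]1(C)C[C@H](O[Si](C)(C)C(C)(C)C)COCc1ccc(OC)cc1)C(O[Si](C)(C)C)(CO[Si](CC)(CC)CC)C(=O)OC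
F5 | step 15 | C11 acetate of aldol adduct 20 (epimers at C7 and C11) | C/C=C/C(=O)C([C@@H](O[Si](CC)(CC)CC)[C@H]1O[C@@]1(C)C[C@H](O[Si](C)(C)C(C)(C)C)COCc1ccc(OC)cc1)C(OC(C)=O)(CO[Si](CC)(CC)CC)C(=O)OC
F6 | step 15 | methyl 4-oxo-2-[(triethylsilyloxy)methyl]hepta-2,5-dienoate bearing on C3 the C6 side chain of 14 (C7=C11 alkene, both geometries) | C/C=C/C(=O)C([C@@H](O[Si](CC)(CC)CC)[C@H]1O[C@@]1(C)C[C@H](O[Si](C)(C)C(C)(C)C)COCc1ccc(OC)cc1)=C(CO[Si](CC)(CC)CC)C(=O)OC
F7 | step 15 | C13 alcohol corresponding to 25 (acetate replaced by hydroxyl) | C/C=C/C(=O)C1=C(CO)C(=O)O[C@H]1[C@H]1O[C@@]1(C)C[C@H](O[Si](C)(C)C(C)(C)C)COCc1ccc(OC)cc1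
F8 | step 19 | (8S)-epimer of 29 | O[C@H]1C[C@H](C)C(=O)[C@@H](O[Si](C)(C)C(C)(C)C)C[C@]2(C)O[C@@H]2[C@@H]2OC(=O)C(COC(C)=O)=C21
F9 | step 8 | (E)-1-bromopent-3-en-2-one | C/C=C/C(=O)CBr
A1 | alternative 1 | (2S,4S,5R,6R,8R,10S)-2-(tert-butyldimethylsilyloxy)-4,5-epoxy-13-(4-methoxybenzyloxy)-1-oxo-8-(triethylsilyloxy)germacr-7(11)-en-12,6-olide | CC[Si](CC)(CC)O[C@@H]1C[C@H](C)C(=O)[C@@H](O[Si](C)(C)C(C)(C)C)C[C@]2(C)O[C@@H]2[C@@H]2OC(=O)C(COCc3ccc(OC)cc3)=C21
A2 | alternative 1 | seco methyl (Z)-3-iodo-2-[(4-methoxybenzyloxy)methyl]alk-2-enoate with C8–OTES, C10 methyl, C1 ketone, C2–OTBS and the C6 epoxy aldehyde terminus | COC(=O)/C(COCc1ccc(OC)cc1)=C(\I)[C@H](O[Si](CC)(CC)CC)C[C@H](C)C(=O)[C@@H](O[Si](C)(C)C(C)(C)C)C[C@]1(C)O[C@@H]1C=O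
A3 | alternative 2 | (2Z,6E)-5-(tert-butyldimethylsilyloxy)-9-(4-methoxybenzyloxy)-3,7-dimethylcyclodeca-2,6-dien-1-one (germacrane C2 and C8 as in the target) | COc1ccc(CO[C@@H]2C/C(C)=C/[C@@H](O[Si](C)(C)C(C)(C)C)C/C(C)=C\C(=O)C2)cc1
A4 | alternative 2 | (1S,5S,6S)-5-(tert-butyldimethylsilyloxy)-1-[(E)-2-(4-methoxybenzyloxy)ethenyl]-3-methyl-6-(prop-1-en-2-yl)cyclohex-2-en-1-ol | C=C(C)[C@H]1[C@@H](O[Si](C)(C)C(C)(C)C)CC(C)=C[C@]1(O)/C=C/OCc1ccc(OC)cc1
A5 | alternative 3 | (4Z,6S,8R,10S)-13-(4-methoxybenzyloxy)-1-oxo-8-(triethylsilyloxy)germacra-4,7(11)-dien-12,6-olide | CC[Si](CC)(CC)O[C@@H]1C[C@H](C)C(=O)CC/C(C)=C\[C@@H]2OC(=O)C(COCc3ccc(OC)cc3)=C21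
A6 | alternative 3 | butenolide bearing the (Z)-2-iodoprop-1-enyl group on C6 and the C8–OTES, C10-methyl chain ending in a 1-hydroxycyclopropyl group on C7 | CC[Si](CC)(CC)O[C@H](C[C@H](C)C1(O)CC1)C1=C(COCc2ccc(OC)cc2)C(=O)O[C@H]1/C=C(/C)I
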